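## Structural features

The target is a eudesmane: ring A (C1–C5, C10) and ring B (C5–C10) share the C5–C10 bond, and a tetrasubstituted C4=C5 alkene makes C5 both a ring-fusion atom and a trigonal carbon. Ring A carries the C15 methyl on C4 and, at C3 (S), the allylic 3β ester of (E)-3-methylpent-2-enoic acid. Ring B carries a methyl acrylate unit (C11, C12, C13) at C7 (R) and an acetate at C8 (R), and C10 (R) is quaternary with the C14 methyl. C7 and C8 are adjacent and cis, and both substituents lie on the face of the C14 methyl, which is 1,3 to C8; C3 is remote from the other three centres. The fragile groups are the acrylate (Michael acceptor), the β,β-disubstituted enoate (E geometry and conjugation are lost through a dienolate or vinylketene), the ionisable allylic C3 ester, and the γ-acetoxy ester, whose deacetylated form closes to the 8,12-lactone. The real difficulty is the quaternary C10 next to trigonal C5 and its correlation with the C7/C8 pair across ring B, with no stereocentre at C5 or C6 to relay information. The key step exploits exactly this: C4–C5–C6 can be carried as an allene whose axis stores the C10 configuration, and the C2–C3–C4–C5 diene of that vinylallene closes rings A and B together onto a C10=C1 alkene, while C7 and C8 ride in as a cis-butyrolactone (C12 to O8) that is also the masked acrylate and acetate.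

## Logic of the disconnections

30 ⇒ 27 + 28. The C3–O acyl bond is cut first because the enoate is the group most easily isomerised. Six carbons are removed and a plain allylic alcohol remains. The forward acylation must avoid any vinylketene or dienolate and must leave acrylate and acetate alone.

27 ⇒ 26. The C3–H bond is cut (carbinol to ketone), because the 4-en-3-one is what the ring construction delivers. The forward reduction must attack only the ketone and from the α face.

26 ⇒ 23 (through 24 and 25). The ester O–CH3 bond and the acetyl–O8 bond are cut and C12 is joined to O8. One cis lactone then stands for both functions and locks the C7/C8 relationship. The forward opening must outrun reclosure.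

23 ⇒ 22 ⇒ 18. C11=C13 is cut and the enone is redrawn as its silyl dienol ether. This leads back to the direct cycloadduct, and the dienol ether protects the ketone while C11 is deprotonated. The forward step must functionalise C11 without touching the dienol ether.

18 ⇒ 17. The strategic cut: C1–C2 and C5–C10 are broken in one retro-[4+2] step and C5=C6 becomes the second double bond of an allene. A tricycle becomes a monocyclic lactone with two side chains, and the C10 centre is exchanged for an axis. The demand is an axially pure 17 and a cycloaddition faster than anything that scrambles the axis.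

17 ⇒ 16 ⇒ 15 ⇒ 14 ⇒ 13. The enol O–Si bond, the C3 oxidation level and then the C4–C15 bond are cut. The axis is traced back to the C6 carbinol centre of 13, which a catalyst can set. The demand is clean anti SN2′ methyl transfer and a C3 oxygen that cannot act as a leaving group.

13 ⇒ 12 ⇒ 11 ⇒ 10. C10=C1 (methylene on a methyl ketone) and C6–H (carbinol from ynone) are cut. Both arms become carbonyl groups of different kind. The reduction must be reagent-controlled at C6 and spare the dialkyl ketone, and the methylenation must be non-basic because the C10 ketone is β to O8.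

10 ⇒ 9 ⇒ 3 + 5. C6–C5 and C10–C14 are cut back to two aldehydes. The whole skeleton of 17 reduces to 3, the alkyne 5 and two one-carbon units. The demand is that the two aldehydes of 3 be told apart, here by the size sensitivity of an organotitanium reagent.

3 ⇒ 1 and 5 ⇒ 4. Rejoining C6 and C10 gives the cyclopentene of 1, which supplies C7 and C8 cis and enantiopure; 5 is the silyl ether of 4. The cleavage must be neutral because C7 is epimerisable in 3.

## Other disconnections considered

Alternative 1: The cut is the C7–C8 bond of ring B. Forward, A2 (ring A complete, a (Z)-2-(bromomethyl)but-2-enoate arm on C5 through C6, an acetaldehyde arm on C10) would be treated with CrCl2 (divalent chromium). The allylchromium would add through its γ-carbon C7 to the C8 aldehyde and give the hydroxy acrylate A1, one acetylation from the target.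
- In its favour: acrylate and free C8 hydroxyl appear in final form in one step, the C3 ester can already be in place, and the reagent tolerates esters. A chair-like cyclic transition state of the Z reagent is the basis for expecting the cis C7/C8 pair.
- Against it here: both new centres must be placed relative to C10 by a quaternary carbon whose C14 methyl and C1 methylene differ little in size, so the 8β/10β relationship rests on a conformational preference. A2 needs an enantioselective synthesis of ring A with C3, the tetrasubstituted alkene and C10 before any of ring B exists. A1 is the γ-hydroxy ester that tends to lactonise.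
- Comparison: on structure, the chosen plan buys C7/C8 and makes C10 last, while this one makes C10 first and C7/C8 last. On mechanism, the chosen plan rests on a geometric necessity and this one on a preference. On step economy, alternative 1 is the better in the end game (no lactone opening, no separate methylenation) and at least the equal in convergence, but it pays with a longer, less certain route to A2.

Alternative 2: The cut is the C7–C11 bond, with C11 delivered from O8. Forward, the bromoacetal A4 of an 8β-hydroxy 4,6-dien-3-one would be treated with Bu3SnH and AIBN. The C11 radical would add 5-exo to C7, the dienone terminus, and hydrogen transfer to the delocalised radical would give the cis-fused lactol ether A3.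
- In its favour: cis fusion at C7/C8 is enforced by the five-membered tether, and a nucleophilic alkyl radical is well matched to an electron-poor diene. The decalin core can come from long-established annulation chemistry; on robustness of ring construction this alternative is the better one.
- Against it here: the step forms one bond and no ring of the target. A4 requires the 8β oxygen to be set relative to C10 on a preformed decalin. A3 still needs oxidation to the lactone and then the whole end game of the chosen route. The intermediate radical can take hydrogen at C4 as well as C6, and tin residues must be removed.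
- Comparison: on structure, both plans pass through the same cis lactone, which the chosen plan buys and this one must create. On mechanism, tether-enforced radical addition is as reliable for C7 as the axis is for C10 (equal on that point), but C8 and C10 are left to earlier steps. On step economy it is worse: one carbon–carbon bond against two bonds and two rings.

Alternative 3: The cuts are C10–C14 and C5–C6 on ring A. Forward, the enone A6 would take methyl from MeMgBr at C10 under Cu(OTf)2 and a chiral N-heterocyclic carbene ligand. The magnesium enolate would be alkylated at C5 by tert-butyl bromoacetate A7 to give the ketone A5.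
- In its favour: quaternary C10 is made by a catalyst from an achiral enone; on this point the alternative is the better one, since no stoichiometric source of chirality is used. Both ring B arms are installed in one flask.
- Against it here: no ring closes. Ring B, C7, C8, the C15 methyl, the C4=C5 alkene and the C3 oxygen are all still missing. The carbonyl of A5 sits at C4, so C3 must be oxidised separately. Such enolates are sluggish toward alkyl halides, and the C5 centre formed is later destroyed.
- Comparison: on structure, it solves only C10, whereas the chosen plan solves C10 and both rings together. On mechanism, catalyst control and axis control are both predictable. On step economy it is clearly longer, because a ring B closure with C7/C8 control must still be added.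

Key step: step 12

Remarks (assumptions on the chemistry):
- Locants C1–C15 are those of the eudesmane skeleton of 30 and are used for every intermediate.
- 1, 4 and isomerically pure 28 are taken as purchasable.
- 17 has C7 S, C8 R and an aS (P-helical) allene. A geometric check shows that this axis, with C7 on the diene face the tether must use, leads to 10R only, so 17, 18 and 30 are mutually consistent and no structure needed correction. It follows that 13 must be 6S.
- Because the C10 carbonyl compounds are β to O8 and C7 is epimerisable, the arms are built with non-basic reagents, and the siloxy diene is made last.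

Step 1
Reactants: 1 (1R,5S)-2-oxabicyclo[3.3.0]oct-6-en-3-one
Product: 3 (2R,3R)-5-oxo-2-(2-oxoethyl)oxolane-3-carbaldehyde, via secondary ozonide 2 (not isolated)
Conditions: O3, CH2Cl2, −78 °C; then PPh3, −78 °C to rt; used crude
Reagents that add atoms: ozone O=[O+][O-]
Why: Ozonolysis with reductive work-up cleaves the only alkene to the C6 and C10 aldehydes under neutral conditions, so the cis C7/C8 pair of 1 is carried over unchanged and the epimerisable C7 and the β-acyloxy aldehyde never see base.

Step 2
Reactants: 4 (R)-but-3-yn-2-ol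
Product: 5 (R)-tert-butyl(but-3-yn-2-yloxy)dimethylsilane
Conditions: TBSCl, imidazole, CH2Cl2, 0 °C to rt
Reagents that add atoms: tert-butyldimethylsilyl chloride CC(C)(C)[Si](C)(C)Cl
Why: Standard silylation; the silyl ether is a non-leaving propargylic oxygen, so the later SN2′ step can expel only the C6 mesylate, and the single enantiomer keeps every intermediate a single diastereomer until C3 is oxidised.

Step 3
Reactants: 3 (2R,3R)-5-oxo-2-(2-oxoethyl)oxolane-3-carbaldehyde; 5 (R)-tert-butyl(but-3-yn-2-yloxy)dimethylsilane
Product: 9 (4S,5R)-4-[(4R)-4-(tert-butyldimethylsilyloxy)-1-hydroxypent-2-yn-1-yl]-5-(2-hydroxypropyl)oxolan-2-one (C6/C10 carbinol epimers), via lithium acetylide 6 (not isolated), via titanium acetylide 7 (not isolated), via C10 methyl carbinol 8 (not isolated)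
Conditions: 5, n-BuLi, THF, −78 °C, then ClTi(Oi-Pr)3 (gives 7); 3, MeTi(Oi-Pr)3 [from MeMgBr + ClTi(Oi-Pr)3] (1.0 equiv), THF, −78 to −40 °C; then 7 (2.2 equiv), −40 to 0 °C; aq NH4Cl
Reagents that add atoms: methylmagnesium bromide C[Mg]Br
Why: Chemoselective organotitanium additions: the non-basic, size-sensitive methyltitanium reagent should take the unbranched C10 aldehyde before the α-branched C6 aldehyde, and the alkynyltitanium then adds at C6; titanium reagents spare the lactone and do not trigger E1cB loss of O8. Both new carbinol centres are unselective and are erased in step 4.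

Step 4
Reactants: 9 (4S,5R)-4-[(4R)-4-(tert-butyldimethylsilyloxy)-1-hydroxypent-2-yn-1-yl]-5-(2-hydroxypropyl)oxolan-2-one
Product: 10 (4R,5R)-4-[(4R)-4-(tert-butyldimethylsilyloxy)pent-2-ynoyl]-5-(2-oxopropyl)oxolan-2-one
Conditions: DMP, NaHCO3, CH2Cl2, 0 °C to rt
Reagents that add atoms: none
Why: Dess–Martin oxidation of both secondary alcohols under buffered conditions gives the ynone and the methyl ketone without enolising C7 or eliminating O8.

Step 5
Reactants: 10 (4R,5R)-4-[(4R)-4-(tert-butyldimethylsilyloxy)pent-2-ynoyl]-5-(2-oxopropyl)oxolan-2-one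
Product: 11 (4S,5R)-4-[(1S,4R)-4-(tert-butyldimethylsilyloxy)-1-hydroxypent-2-yn-1-yl]-5-(2-oxopropyl)oxolan-2-one
Conditions: Ru[(S,S)-TsNCHPhCHPhNH](p-cymene) (cat.), i-PrOH, rt
Reagents that add atoms: none
Why: Noyori asymmetric transfer hydrogenation reduces the ynone far faster than the dialkyl ketone, and the catalyst sets C6; the (S,S) ligand is expected to give the 6S carbinol because the alkynyl group plays the role of the aryl group of aryl ketones (sense to be confirmed by Mosher analysis). The preformed amido complex needs no added base.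

Step 6
Reactants: 11 (4S,5R)-4-[(1S,4R)-4-(tert-butyldimethylsilyloxy)-1-hydroxypent-2-yn-1-yl]-5-(2-oxopropyl)oxolan-2-one
Product: 12 (4S,5R)-4-[(1S,4R)-4-(tert-butyldimethylsilyloxy)-1-hydroxypent-2-yn-1-yl]-5-(2-methylprop-2-en-1-yl)oxolan-2-one
Conditions: Zn, CH2Br2, TiCl4, THF/CH2Cl2, 0 °C to rt
Reagents that add atoms: dibromomethane BrCBr
Why: Takai–Lombardo methylenation uses a non-basic gem-dimetallic reagent, so the β-acyloxy ketone becomes the C10=C1 alkene without E1cB ring opening; lactone, silyl ether, alkyne and free hydroxyl are tolerated.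

Step 7
Reactants: 12 (4S,5R)-4-[(1S,4R)-4-(tert-butyldimethylsilyloxy)-1-hydroxypent-2-yn-1-yl]-5-(2-methylprop-2-en-1-yl)oxolan-2-one
Product: 13 (4R,5R)-4-[(1S,4R)-4-(tert-butyldimethylsilyloxy)-1-(methanesulfonyloxy)pent-2-yn-1-yl]-5-(2-methylprop-2-en-1-yl)oxolan-2-one
Conditions: MsCl, Et3N, CH2Cl2, −40 °C; used crude
Reagents that add atoms: methanesulfonyl chloride CS(=O)(=O)Cl
Why: Mesylation at low temperature; only the O–H bond reacts, so C6 keeps its configuration, and prompt sulfonylation leaves the C6 hydroxyl no time to transfer the lactone acyl group.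

Step 8
Reactants: 13 (4R,5R)-4-[(1S,4R)-4-(tert-butyldimethylsilyloxy)-1-(methanesulfonyloxy)pent-2-yn-1-yl]-5-(2-methylprop-2-en-1-yl)oxolan-2-one
Product: 14 (4S,5R)-4-[(aS,4R)-4-(tert-butyldimethylsilyloxy)-3-methylpenta-1,2-dien-1-yl]-5-(2-methylprop-2-en-1-yl)oxolan-2-one
Conditions: MeMgBr, CuBr·SMe2, LiBr, THF, −78 to −40 °C
Reagents that add atoms: methylmagnesium bromide C[Mg]Br
Why: Anti SN2′ substitution of a propargylic mesylate by the organocopper reagent MeCu·MgBr2·LiBr: methyl enters at C4 on the face opposite the leaving group, so the 6S centre is translated into the aS axis. The reagent does not attack the lactone and is less prone than lithium cuprates to racemise allenes.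

Step 9
Reactants: 14 (4S,5R)-4-[(aS,4R)-4-(tert-butyldimethylsilyloxy)-3-methylpenta-1,2-dien-1-yl]-5-(2-methylprop-2-en-1-yl)oxolan-2-one
Product: 15 (4S,5R)-4-[(aS,4R)-4-hydroxy-3-methylpenta-1,2-dien-1-yl]-5-(2-methylprop-2-en-1-yl)oxolan-2-one
Conditions: TBAF, AcOH, THF, 0 °C to rt
Reagents that add atoms: none
Why: Fluoride cleavage of the silyl ether, buffered with AcOH so that the lactone is not opened and the allene is not isomerised.

Step 10
Reactants: 15 (4S,5R)-4-[(aS,4R)-4-hydroxy-3-methylpenta-1,2-dien-1-yl]-5-(2-methylprop-2-en-1-yl)oxolan-2-one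
Product: 16 (4S,5R)-4-[(aS)-3-methyl-4-oxopenta-1,2-dien-1-yl]-5-(2-methylprop-2-en-1-yl)oxolan-2-one
Conditions: DMP, NaHCO3, CH2Cl2, 0 °C to rt
Reagents that add atoms: none
Why: Dess–Martin oxidation of the α-allenic alcohol to the allenyl ketone under neutral conditions; the C3 stereocentre disappears and the axis is untouched.

Step 11
Reactants: 16 (4S,5R)-4-[(aS)-3-methyl-4-oxopenta-1,2-dien-1-yl]-5-(2-methylprop-2-en-1-yl)oxolan-2-one
Product: 17 (4S,5R)-4-[(aS)-4-(tert-butyldimethylsilyloxy)-3-methylpenta-1,2,4-trien-1-yl]-5-(2-methylprop-2-en-1-yl)oxolan-2-one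
Conditions: TBSOTf, Et3N, CH2Cl2, −78 to 0 °C; filtration through basic alumina; used at once
Reagents that add atoms: tert-butyldimethylsilyl trifluoromethanesulfonate CC(C)(C)[Si](C)(C)OS(=O)(=O)C(F)(F)F
Why: Soft enolisation and silylation: the ketone can enolise only toward the C2 methyl and is silylated much faster than the lactone, which gives the 2-siloxy diene of the vinylallene.

Step 12
Reactants: 17 (4S,5R)-4-[(aS)-4-(tert-butyldimethylsilyloxy)-3-methylpenta-1,2,4-trien-1-yl]-5-(2-methylprop-2-en-1-yl)oxolan-2-one
Product: 18 (7S,8R,10R)-3-(tert-butyldimethylsilyloxy)-13-noreudesma-3,5-dien-12,8-olide (cis lactone with 8β-O and 10β-methyl)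
Conditions: PhMe (0.01 M), BHT (cat.), 110 °C, sealed tube
Reagents that add atoms: none
Why: Thermal intramolecular Diels–Alder reaction of a 2-siloxy vinylallene, a known reaction type for tethered unactivated alkenes with axis-to-centre chirality transfer. The s-cis diene C2=C3–C4=C5 adds suprafacially to C10=C1 in a concerted, asynchronous [4+2] step that forms C1–C2 and C5–C10. Ring A closes as the six-membered ring of the cycloadduct and ring B as the six-membered ring defined by the three-atom tether C7–C8–C9, fused through C5–C10. The only new stereocentre is C10, and it is controlled by the allene axis: C7 on C6 stands perpendicular to the diene plane and can deliver the alkene only to the diene face on its own side, and only with C9 turned toward C6, since the other alkene face would require a trans double bond in ring B. With the aS axis this should give 10R with C14 cis to the lactone, while C7 and C8 are spectators that must only tolerate the tether geometry. The orthogonal C5=C6 bond survives, so C5 stays trigonal and the product is the extended silyl enol ether of the 4-en-3-one. The step needs intramolecular addition to beat dimerisation and cycloaddition to beat loss of axial purity; high dilution, the strain released by the cumulene and a radical inhibitor are meant to secure this. The electron-rich diene and the unactivated 1,1-disubstituted alkene are not polarity-matched, which is why heating is planned.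

Step 13
Reactants: 18 (7S,8R,10R)-3-(tert-butyldimethylsilyloxy)-13-noreudesma-3,5-dien-12,8-olide
Product: 22 (7R,8R,10R)-3-(tert-butyldimethylsilyloxy)eudesma-3,5,11(13)-trien-12,8-olide, via lithium enolate 19 (not isolated), via Mannich base 20 (not isolated), via ammonium iodide 21 (not isolated)
Conditions: LiN(i-Pr)2, THF, −78 °C; CH2=NMe2+ I− (1.05 equiv), −78 to 0 °C; MeI, THF, rt; aq NaHCO3, CH2Cl2, rt
Reagents that add atoms: N,N-dimethylmethyleneiminium iodide C=[N+](C)C.[I-]
Why: Lactone α-methylenation by Mannich reaction of the lithium enolate with the iminium salt, N-methylation and β-elimination. C11 is the only acidic site because the C3 ketone is still masked as the silyl dienol ether, and the transient C11 centre is lost on elimination.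

Step 14
Reactants: 22 (7R,8R,10R)-3-(tert-butyldimethylsilyloxy)eudesma-3,5,11(13)-trien-12,8-olide
Product: 23 (7R,8R,10R)-3-oxoeudesma-4,11(13)-dien-12,8-olide
Conditions: 1 M HCl, THF, rt
Reagents that add atoms: none
Why: Acid hydrolysis of the silyl dienol ether; protonation at C6 under equilibrating conditions gives the conjugated 4-en-3-one, and C7 is not α to a carbonyl so it cannot epimerise.

Step 15
Reactants: 23 (7R,8R,10R)-3-oxoeudesma-4,11(13)-dien-12,8-olide
Product: 26 methyl (7R,8R,10R)-8-acetoxy-3-oxoeudesma-4,11(13)-dien-12-oate, via potassium carboxylate 24 (not isolated), via hydroxy ester 25 (not isolated)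
Conditions: KOH (1.05 equiv), THF/H2O, 0 °C (degassed); evaporate; MeI, DMF, rt; then Ac2O, pyridine, DMAP (cat.), rt
Reagents that add atoms: potassium hydroxide [K+].[OH-]; iodomethane CI; acetic anhydride CC(=O)OC(C)=O
Why: Saponification of the α-methylene lactone (the way alantolactone-type lactones are opened to their hydroxy acids), O-methylation of the carboxylate and acetylation of the 8β hydroxyl in the same flask, so the γ-hydroxy ester is trapped before it can reclose. C8 keeps its configuration because the acyl–oxygen bond is the one that breaks.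

Step 16
Reactants: 26 methyl (7R,8R,10R)-8-acetoxy-3-oxoeudesma-4,11(13)-dien-12-oate
Product: 27 methyl (3S,7R,8R,10R)-8-acetoxy-3-hydroxyeudesma-4,11(13)-dien-12-oate
Conditions: NaBH4, CeCl3·7H2O, MeOH, −78 °C
Reagents that add atoms: none
Why: Luche reduction: 1,2-reduction of the enone is much faster than attack on the acrylate or the esters. Hydride should enter axially from the α face, anti to the axial C14 methyl, to give the pseudoequatorial 3β (S) alcohol, as is usual for 10β-methyl 4-en-3-ones.

Step 17
Reactants: 27 methyl (3S,7R,8R,10R)-8-acetoxy-3-hydroxyeudesma-4,11(13)-dien-12-oate; 28 (E)-3-methylpent-2-enoic acid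
Product: 30 methyl (3S,7R,8R,10R)-8-acetoxy-3-[(E)-3-methylpent-2-enoyloxy]eudesma-4,11(13)-dien-12-oate, via acid chloride 29 (not isolated)
Conditions: 28, (COCl)2, DMF (cat.), CH2Cl2, 0 °C; then 27, pyridine, DMAP (cat.), CH2Cl2, 0 °C
Reagents that add atoms: none
Why: Acylation with the acid chloride and pyridine; the weak base is chosen so that no vinylketene or dienolate forms and the E geometry and conjugation of the enoate are kept. C3 retains its configuration because only the O–H bond reacts.

## Compound list

1 | (1R,5S)-2-oxabicyclo[3.3.0]oct-6-en-3-one | O=C1C[C@H]2C=CC[C@H]2O1 | starting material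
2 | secondary ozonide of 1 (1,2,4-trioxolane across C6 and C10) | O=C1C[C@H]2C3OOC(O3)C[C@H]2O1 | intermediate
3 | (2R,3R)-5-oxo-2-(2-oxoethyl)oxolane-3-carbaldehyde (cis dialdehyde) | O=C1C[C@@H](C=O)[C@@H](CC=O)O1 | intermediate
4 | (R)-but-3-yn-2-ol | C[C@@H](O)C#C | starting material
5 | (R)-tert-butyl(but-3-yn-2-yloxy)dimethylsilane | C[C@@H](O[Si](C)(C)C(C)(C)C)C#C | intermediate
6 | lithium acetylide of 5 | [Li]C#C[C@@H](C)O[Si](C)(C)C(C)(C)C | intermediate
7 | triisopropoxytitanium acetylide of 5 | CC(C)O[Ti](OC(C)C)(OC(C)C)C#C[C@@H](C)O[Si](C)(C)C(C)(C)C | intermediate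
8 | (2R,3R)-2-(2-hydroxypropyl)-5-oxooxolane-3-carbaldehyde, C10 epimers, formed as its titanium alkoxide | O=C1C[C@@H](C=O)[C@@H](CC(C)O)O1 | intermediate
9 | (4S,5R)-4-[(4R)-4-(tert-butyldimethylsilyloxy)-1-hydroxypent-2-yn-1-yl]-5-(2-hydroxypropyl)oxolan-2-one, C6 and C10 carbinol epimers | O=C1C[C@@H](C(O)C#C[C@@H](C)O[Si](C)(C)C(C)(C)C)[C@@H](CC(C)O)O1 | intermediate
10 | (4R,5R)-4-[(4R)-4-(tert-butyldimethylsilyloxy)pent-2-ynoyl]-5-(2-oxopropyl)oxolan-2-one | O=C1C[C@@H](C(=O)C#C[C@@H](C)O[Si](C)(C)C(C)(C)C)[C@@H](CC(C)=O)O1 | intermediate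
11 | (4S,5R)-4-[(1S,4R)-4-(tert-butyldimethylsilyloxy)-1-hydroxypent-2-yn-1-yl]-5-(2-oxopropyl)oxolan-2-one | O=C1C[C@@H]([C@H](O)C#C[C@@H](C)O[Si](C)(C)C(C)(C)C)[C@@H](CC(C)=O)O1 | intermediate
12 | (4S,5R)-4-[(1S,4R)-4-(tert-butyldimethylsilyloxy)-1-hydroxypent-2-yn-1-yl]-5-(2-methylprop-2-en-1-yl)oxolan-2-one | O=C1C[C@@H]([C@H](O)C#C[C@@H](C)O[Si](C)(C)C(C)(C)C)[C@@H](CC(C)=C)O1 | intermediate
13 | (4R,5R)-4-[(1S,4R)-4-(tert-butyldimethylsilyloxy)-1-(methanesulfonyloxy)pent-2-yn-1-yl]-5-(2-methylprop-2-en-1-yl)oxolan-2-one | O=C1C[C@@H]([C@H](OS(C)(=O)=O)C#C[C@@H](C)O[Si](C)(C)C(C)(C)C)[C@@H](CC(C)=C)O1 | intermediate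
14 | (4S,5R)-4-[(aS,4R)-4-(tert-butyldimethylsilyloxy)-3-methylpenta-1,2-dien-1-yl]-5-(2-methylprop-2-en-1-yl)oxolan-2-one | O=C1C[C@@H](C([H])=[C@@]=C(C)[C@@H](C)O[Si](C)(C)C(C)(C)C)[C@@H](CC(C)=C)O1 | intermediate
15 | (4S,5R)-4-[(aS,4R)-4-hydroxy-3-methylpenta-1,2-dien-1-yl]-5-(2-methylprop-2-en-1-yl)oxolan-2-one | O=C1C[C@@H](C([H])=[C@@]=C(C)[C@@H](C)O)[C@@H](CC(C)=C)O1 | intermediate
16 | (4S,5R)-4-[(aS)-3-methyl-4-oxopenta-1,2-dien-1-yl]-5-(2-methylprop-2-en-1-yl)oxolan-2-one | O=C1C[C@@H](C([H])=[C@@]=C(C)C(C)=O)[C@@H](CC(C)=C)O1 | intermediate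
17 | (4S,5R)-4-[(aS)-4-(tert-butyldimethylsilyloxy)-3-methylpenta-1,2,4-trien-1-yl]-5-(2-methylprop-2-en-1-yl)oxolan-2-one (key-step precursor) | C=C(O[Si](C)(C)C(C)(C)C)C(C)=[C@@]=C([H])[C@@H]1CC(=O)O[C@@H]1CC(C)=C | intermediate
18 | (7S,8R,10R)-3-(tert-butyldimethylsilyloxy)-13-noreudesma-3,5-dien-12,8-olide (key-step product; cis lactone, 8β-O, 10β-methyl) | O=C1C[C@H]2C=C3C(C)=C(O[Si](C)(C)C(C)(C)C)CC[C@]3(C)C[C@H]2O1 | intermediate
19 | lithium enolate of 18 (C11=C12) | [Li]OC1=C[C@H]2C=C3C(C)=C(O[Si](C)(C)C(C)(C)C)CC[C@]3(C)C[C@H]2O1 | intermediate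
20 | 11-(dimethylaminomethyl) derivative of 18, C11 epimers | O=C1C(CN(C)C)[C@H]2C=C3C(C)=C(O[Si](C)(C)C(C)(C)C)CC[C@]3(C)C[C@H]2O1 | intermediate
21 | N-methyl ammonium iodide of 20 | O=C1C(C[N+](C)(C)C)[C@H]2C=C3C(C)=C(O[Si](C)(C)C(C)(C)C)CC[C@]3(C)C[C@H]2O1.[I-] | intermediate
22 | (7R,8R,10R)-3-(tert-butyldimethylsilyloxy)eudesma-3,5,11(13)-trien-12,8-olide | O=C1C(=C)[C@H]2C=C3C(C)=C(O[Si](C)(C)C(C)(C)C)CC[C@]3(C)C[C@H]2O1 | intermediate
23 | (7R,8R,10R)-3-oxoeudesma-4,11(13)-dien-12,8-olide | O=C1C(=C)[C@H]2CC3=C(C)C(=O)CC[C@]3(C)C[C@H]2O1 | intermediate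
24 | potassium (7R,8R,10R)-8-hydroxy-3-oxoeudesma-4,11(13)-dien-12-oate | [K+].[O-]C(=O)C(=C)[C@H]1CC2=C(C)C(=O)CC[C@]2(C)C[C@H]1O | intermediate
25 | methyl (7R,8R,10R)-8-hydroxy-3-oxoeudesma-4,11(13)-dien-12-oate | C=C(C(=O)OC)[C@H]1CC2=C(C)C(=O)CC[C@]2(C)C[C@H]1O | intermediate
26 | methyl (7R,8R,10R)-8-acetoxy-3-oxoeudesma-4,11(13)-dien-12-oate | C=C(C(=O)OC)[C@H]1CC2=C(C)C(=O)CC[C@]2(C)C[C@H]1OC(C)=O | intermediate
27 | methyl (3S,7R,8R,10R)-8-acetoxy-3-hydroxyeudesma-4,11(13)-dien-12-oate | C=C(C(=O)OC)[C@H]1CC2=C(C)[C@@H](O)CC[C@]2(C)C[C@H]1OC(C)=O | intermediate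
28 | (E)-3-methylpent-2-enoic acid | CC/C(C)=C/C(=O)O | starting material
29 | (E)-3-methylpent-2-enoyl chloride | CC/C(C)=C/C(=O)Cl | intermediate
30 | methyl (3S,7R,8R,10R)-8-acetoxy-3-[(E)-3-methylpent-2-enoyloxy]eudesma-4,11(13)-dien-12-oate | C=C(C(=O)OC)[C@H]1CC2=C(C)[C@@H](OC(=O)/C=C(\C)CC)CC[C@]2(C)C[C@H]1OC(C)=O | target

## Step count and least certain steps

Total: 17 steps. Longest linear sequence: 16 steps (from 1 through steps 1 and 3–17; the branch from 4 through steps 2–17 is equally long).

Step 12 (key step). What may go wrong: cycloaddition onto an unactivated, 1,1-disubstituted alkene may be too slow, so that reversible electrocyclisation of the vinylallene, dimerisation or hydrolysis of the silyl enol ether take over and axial purity is eroded before the ring closes. Fallback, from 17 back to 18: the same two bonds are made by a metal-templated [4+2] reaction instead of a pericyclic one. [Rh(cod)(C10H8)]SbF6, a cationic complex of monovalent rhodium, in CH2Cl2 at room temperature would bind diene and alkene, form a rhodacycle by oxidative cyclisation and release 18 by reductive elimination. This type of catalysis is known for dienes with tethered unactivated alkenes and for vinylallenes as four-carbon partners, and the tether still confines the alkene to the C7 face. No new compound is involved.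

Step 3. What may go wrong: incomplete discrimination between the two aldehydes in the first addition (methyl transfer to C6, or double addition), and slow alkynyl transfer because the C6 aldehyde is tied up as a titanium lactolate with the new C10 alkoxide. Fallback, from 3 back to 10: the aldehydes are told apart by protection instead of by rate.
- NaBH4 in MeOH at −78 °C reduces 3 to (4S,5R)-5-(2-hydroxyethyl)-4-(hydroxymethyl)oxolan-2-one F1.
- TrCl and pyridine protect the less hindered C10 hydroxyl to give the C10 trityl ether F2.
- Dess–Martin oxidation gives the C6 aldehyde F3.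
- The titanium acetylide 7 adds to give the C6 propargylic alcohol F4.
- Formic acid in ether removes the trityl group to give the C6,C10 diol F5.
- Dess–Martin oxidation gives the ynone aldehyde F6.
- MeTi(Oi-Pr)3 adds only to the aldehyde to give the C10 methyl carbinol F7, and a last Dess–Martin oxidation returns to 10.

Step 13. What may go wrong: attack of the iminium salt on the silyl dienol ether (at C4 or C6) once the mixture is warmed, and loss of the dienol ether during quaternisation and elimination. Fallback, from 18 back to 27: the ketone is unmasked and reduced first, and the alcohol, not the dienol ether, is carried as a silyl ether.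
- 1 M HCl in THF gives the 13-nor enone lactone F8.
- Luche reduction gives the 3β alcohol F9.
- TBSCl and imidazole give the 3β silyl ether F10.
- LiN(i-Pr)2, the iminium iodide, MeI and NaHCO3 as in step 13 give the α-methylene lactone F11.
- KOH, MeI and Ac2O as in step 15 give the 3-silyloxy 8-acetoxy methyl ester F12.
- HF·pyridine in THF removes the silyl group and returns to 27.

This order also keeps the borohydride away from the acrylate.

Step 15. What may go wrong: reclosure of the γ-hydroxy ester to the lactone before the hydroxyl is acetylated, and conjugate addition of hydroxide to the methylene lactone. Fallback, from 22 back to 26: the lactone is opened by reduction, so no γ-hydroxy ester is ever present.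
- i-Bu2AlH in CH2Cl2 reduces 22 to the C8,C12 diol F13.
- TBSCl and imidazole silylate the primary allylic hydroxyl to give the C12 silyl ether F14.
- Ac2O, pyridine and DMAP give the C8 acetate F15.
- 1 M HCl in THF hydrolyses the dienol ether and the primary silyl ether to give the C12 allylic alcohol enone F16.
- MnO2 gives the enal F17.
- Pinnick oxidation (NaClO2, NaH2PO4, 2-methylbut-2-ene) gives the acrylic acid F18.
- TMSCHN2 in MeOH/PhMe returns to 26.

Step 17. What may go wrong: slow acylation of the hindered allylic alcohol, and, once more base or DMAP is used to force it, loss of E geometry and conjugation of the acyl donor through a vinylketene or dienolate. Fallback, from 27 back to 30: the enoate is built on the alcohol with its geometry set by a stereospecific coupling.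
- 2,2-Dimethyl-5-propanoyl-1,3-dioxane-4,6-dione in PhMe at 90 °C transfers a propionylketene to 27 and gives the 3-oxopentanoate F19.
- Tf2O, LiOTf and i-Pr2NEt in CH2Cl2 at 0 °C give, through the lithium chelate, the Z enol triflate F20.
- Negishi coupling with MeZnCl and Pd(PPh3)4 (zerovalent palladium) in THF replaces the triflate by methyl with retention. Methyl then stands cis to the ester carbonyl and ethyl trans, which is the E enoate of 30.

## Further compounds

F0 | step 12 | none | none
F1 | step 3 | (4S,5R)-5-(2-hydroxyethyl)-4-(hydroxymethyl)oxolan-2-one | O=C1C[C@@H](CO)[C@@H](CCO)O1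
F2 | step 3 | C10 trityl ether of F1 | O=C1C[C@@H](CO)[C@@H](CCOC(c2ccccc2)(c2ccccc2)c2ccccc2)O1
F3 | step 3 | C6 aldehyde with C10 trityl ether | O=C1C[C@@H](C=O)[C@@H](CCOC(c2ccccc2)(c2ccccc2)c2ccccc2)O1
F4 | step 3 | C6 propargylic alcohol (C6 epimers) with C10 trityl ether | O=C1C[C@@H](C(O)C#C[C@@H](C)O[Si](C)(C)C(C)(C)C)[C@@H](CCOC(c2ccccc2)(c2ccccc2)c2ccccc2)O1
F5 | step 3 | C6,C10 diol (C6 epimers) | O=C1C[C@@H](C(O)C#C[C@@H](C)O[Si](C)(C)C(C)(C)C)[C@@H](CCO)O1
F6 | step 3 | ynone aldehyde | O=C1C[C@@H](C(=O)C#C[C@@H](C)O[Si](C)(C)C(C)(C)C)[C@@H](CC=O)O1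
F7 | step 3 | ynone with C10 methyl carbinol (C10 epimers) | O=C1C[C@@H](C(=O)C#C[C@@H](C)O[Si](C)(C)C(C)(C)C)[C@@H](CC(C)O)O1
F8 | step 13 | (7R,8R,10R)-3-oxo-13-noreudesm-4-en-12,8-olide | O=C1C[C@H]2CC3=C(C)C(=O)CC[C@]3(C)C[C@H]2O1
F9 | step 13 | 3β-hydroxy-13-noreudesm-4-en-12,8-olide | O=C1C[C@H]2CC3=C(C)[C@@H](O)CC[C@]3(C)C[C@H]2O1
F10 | step 13 | 3β-(tert-butyldimethylsilyloxy)-13-noreudesm-4-en-12,8-olide | O=C1C[C@H]2CC3=C(C)[C@@H](O[Si](C)(C)C(C)(C)C)CC[C@]3(C)C[C@H]2O1
F11 | step 13 | 3β-(tert-butyldimethylsilyloxy)eudesma-4,11(13)-dien-12,8-olide | O=C1C(=C)[C@H]2CC3=C(C)[C@@H](O[Si](C)(C)C(C)(C)C)CC[C@]3(C)C[C@H]2O1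
F12 | step 13 | methyl 8β-acetoxy-3β-(tert-butyldimethylsilyloxy)eudesma-4,11(13)-dien-12-oate | C=C(C(=O)OC)[C@H]1CC2=C(C)[C@@H](O[Si](C)(C)C(C)(C)C)CC[C@]2(C)C[C@H]1OC(C)=O
F13 | step 15 | 3-(tert-butyldimethylsilyloxy)eudesma-3,5,11(13)-triene-8β,12-diol | C=C(CO)[C@H]1C=C2C(C)=C(O[Si](C)(C)C(C)(C)C)CC[C@]2(C)C[C@H]1O
F14 | step 15 | C12 tert-butyldimethylsilyl ether of F13 | C=C(CO[Si](C)(C)C(C)(C)C)[C@H]1C=C2C(C)=C(O[Si](C)(C)C(C)(C)C)CC[C@]2(C)C[C@H]1O
F15 | step 15 | C8 acetate of F14 | C=C(CO[Si](C)(C)C(C)(C)C)[C@H]1C=C2C(C)=C(O[Si](C)(C)C(C)(C)C)CC[C@]2(C)C[C@H]1OC(C)=O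
F16 | step 15 | 8β-acetoxy-12-hydroxyeudesma-4,11(13)-dien-3-one | C=C(CO)[C@H]1CC2=C(C)C(=O)CC[C@]2(C)C[C@H]1OC(C)=O
F17 | step 15 | 8β-acetoxy-3-oxoeudesma-4,11(13)-dien-12-al | C=C(C=O)[C@H]1CC2=C(C)C(=O)CC[C@]2(C)C[C@H]1OC(C)=O
F18 | step 15 | 8β-acetoxy-3-oxoeudesma-4,11(13)-dien-12-oic acid | C=C(C(=O)O)[C@H]1CC2=C(C)C(=O)CC[C@]2(C)C[C@H]1OC(C)=O
F19 | step 17 | methyl 8β-acetoxy-3β-(3-oxopentanoyloxy)eudesma-4,11(13)-dien-12-oate | C=C(C(=O)OC)[C@H]1CC2=C(C)[C@@H](OC(=O)CC(=O)CC)CC[C@]2(C)C[C@H]1OC(C)=O
F20 | step 17 | Z enol triflate of F19 | C=C(C(=O)OC)[C@H]1CC2=C(C)[C@@H](OC(=O)/C=C(\OS(=O)(=O)C(F)(F)F)CC)CC[C@]2(C)C[C@H]1OC(C)=O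
A1 | alternative 1 | methyl 8β-hydroxy-3β-[(E)-3-methylpent-2-enoyloxy]eudesma-4,11(13)-dien-12-oate (8-O-deacetyl target) | C=C(C(=O)OC)[C@H]1CC2=C(C)[C@@H](OC(=O)/C=C(\C)CC)CC[C@]2(C)C[C@H]1O
A2 | alternative 1 | ring A aldehyde with Z allylic bromide arm on C5 and acetaldehyde arm on C10 | BrC/C(C(=O)OC)=C\CC1=C(C)[C@@H](OC(=O)/C=C(\C)CC)CC[C@]1(C)CC=O
A3 | alternative 2 | cis-fused ethoxy lactol ether of the 8β-oxygenated 13-nor 4-en-3-one | CCOC1C[C@H]2CC3=C(C)C(=O)CC[C@]3(C)C[C@H]2O1
A4 | alternative 2 | bromoacetal of 8β-hydroxy-11,12,13-trinoreudesma-4,6-dien-3-one | CCOC(CBr)O[C@@H]1C[C@@]2(C)CCC(=O)C(C)=C2C=C1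
A5 | alternative 3 | 2,3,3-trisubstituted cyclohexanone with quaternary C10 and both ring B arms | O=C1CCC[C@](C)(CCO[Si](C)(C)C(C)(C)C)[C@H]1CC(=O)OC(C)(C)C
A6 | alternative 3 | 3-[2-(tert-butyldimethylsilyloxy)ethyl]cyclohex-2-en-1-one | O=C1CCCC(CCO[Si](C)(C)C(C)(C)C)=C1
A7 | alternative 3 | tert-butyl bromoacetate | CC(C)(C)OC(=O)CBr
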